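**Retrosynthetic overview**
1. The side chain goes on last. The C5–CH2 bond comes from a B-alkyl Suzuki coupling of the 5-iodide with hydroborated 2-methylbut-3-en-2-ol, and the iodide comes from the 5-unsubstituted benzofuran, ortho to its free 4-OH.
2. The furan is the only ring built; benzene rings A and B are bought. It closes O1–C2 from ring B–CO–CH(ring A)–CH(OMe)2, whose acetal carbon becomes the 3-CHO. Ring A is mirror-symmetric at that stage, so either phenol gives the same benzofuran.
3. The key disconnection is C3–C3a. An α-keto carbon is made electrophilic as its phenyl-λ3-iodanyl derivative (an enolonium equivalent) and captures the ipso carbon of electron-rich ring A in a 1,2-aryl shift of a chalcone.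
4. The chalcone comes from a Claisen–Schmidt condensation. The aldehyde half is made from 5-methoxyresorcinol (MOM, ortho-lithiation, DMF) and the ketone half from 4'-hydroxy-2'-methoxyacetophenone (MOM).

Assumption: the target has no stereocentre, stereogenic axis or stereogenic alkene, so it is achiral and there is no enantiomer to select. Stereocentres occur only in transient racemic intermediates and are erased.

**Step 1**
Reactants: 1 5-methoxyresorcinol (5-methoxybenzene-1,3-diol)
Product: 2 1-methoxy-3,5-bis(methoxymethoxy)benzene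
Conditions: NaH (2.4 equiv), DMF, 0 °C; MOMCl (2.3 equiv), 0 °C to rt
Reagents that add atoms: chloromethyl methyl ether (MOMCl), COCCl
Why: Double Williamson-type O-alkylation of the two equivalent phenoxides; MOM directs the lithiation of step 2, survives KOH and the oxidant, and leaves under the acid that step 5 generates itself.

**Step 2**
Reactants: 2 1-methoxy-3,5-bis(methoxymethoxy)benzene
Product: 4 4-methoxy-2,6-bis(methoxymethoxy)benzaldehyde, via aryllithium 3 (not isolated)
Conditions: n-BuLi (1.15 equiv), THF, 0 °C, 1 h; DMF (2 equiv), 0 °C to rt; H2O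
Reagents that add atoms: N,N-dimethylformamide, CN(C)C=O (formyl group); n-butyllithium, [Li]CCCC (lithium, held in 3 only)
Why: Directed ortho-metalation, in which the position flanked by two chelating OMOM groups is the best coordinated and most acidic site, so lithiation and Bouveault-type formylation place the carbonyl carbon on the symmetry axis of ring A.

**Step 3**
Reactants: 5 1-(4-hydroxy-2-methoxyphenyl)ethanone
Product: 6 1-[2-methoxy-4-(methoxymethoxy)phenyl]ethanone
Conditions: MOMCl (1.3 equiv), K2CO3 (2 equiv), acetone, 0 °C to rt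
Reagents that add atoms: chloromethyl methyl ether (MOMCl), COCCl
Why: Williamson-type O-alkylation of the only phenol, which masks it against the trivalent iodine oxidant of step 5.

**Step 4**
Reactants: 4 4-methoxy-2,6-bis(methoxymethoxy)benzaldehyde; 6 1-[2-methoxy-4-(methoxymethoxy)phenyl]ethanone
Product: 7 (E)-1-[2-methoxy-4-(methoxymethoxy)phenyl]-3-[4-methoxy-2,6-bis(methoxymethoxy)phenyl]prop-2-en-1-one
Conditions: KOH (3 equiv), EtOH, rt, 36 h
Reagents that add atoms: none
Why: Claisen–Schmidt condensation (aldol addition, then E1cB loss of water) between a non-enolisable aldehyde and a methyl ketone gives the thermodynamically preferred E-enone.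

**Step 5 (key step)**
Reactants: 7 (E)-chalcone
Product: 11 4-hydroxy-2-(4-hydroxy-2-methoxyphenyl)-6-methoxy-1-benzofuran-3-carbaldehyde, via iodonium tosylate 8 (not isolated), via dimethyl acetal 9 (not isolated), via cyclic methyl acetal 10 (not isolated)
Conditions: PhI(OH)OTs (1.0 equiv), MeOH, 0 °C to rt, 2 h; 40 °C, 6 h; evaporate; (CF3)2CHOH, rt, 2 h
Reagents that add atoms: [hydroxy(tosyloxy)iodo]benzene, OI(c1ccccc1)OS(=O)(=O)c1ccc(C)cc1 (PhI and tosylate, held in 8 only); methanol, CO (methoxy groups of 8, 9 and 10; none is left in 11)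
Why: Hypervalent-iodine oxidative 1,2-aryl migration of a chalcone: the trivalent iodine reagent and methanol add across the push–pull alkene to give 8, whose α-keto carbon is now an enolonium-type acceptor, so ring A shifts from Cβ to Cα through a phenonium ion as PhI leaves, joining two carbons that are both nucleophilic in normal polarity and turning Cβ into the acetal of 9; the TsOH released then methanolyses the three MOM ethers and closes 10, and in the strongly ionising, weakly nucleophilic (CF3)2CHOH 10 reopens and the phenol recloses on the ketone, aromatising to the 3-formyl rather than the 3-aroyl benzofuran, with both phenols equivalent by symmetry and the racemic stereocentres of 8–10 erased.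

**Step 6**
Reactants: 11 4-hydroxy-2-(4-hydroxy-2-methoxyphenyl)-6-methoxy-1-benzofuran-3-carbaldehyde
Product: 12 4-hydroxy-2-(4-hydroxy-2-methoxyphenyl)-5-iodo-6-methoxy-1-benzofuran-3-carbaldehyde
Conditions: NIS (1.0 equiv), DMF, 0 °C to rt, dark
Reagents that add atoms: N-iodosuccinimide, O=C1CCC(=O)N1I
Why: Electrophilic aromatic iodination (SEAr) under neutral conditions: ring A carries three oxygen donors and its free, carbonyl-hydrogen-bonded 4-OH steers iodine to its only open ortho position C5 (5-hydroxy-7-alkoxyflavones iodinate at C6 in the same way), while ring B is drained by conjugation with the formyl group.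

**Step 7**
Reactants: 12 5-iodobenzofuran carbaldehyde; 13 2-methylbut-3-en-2-ol
Product: 15 4-hydroxy-5-(3-hydroxy-3-methylbutyl)-2-(4-hydroxy-2-methoxyphenyl)-6-methoxy-1-benzofuran-3-carbaldehyde (target), via B-alkyl borane 14 (not isolated)
Conditions: 13 (1.6 equiv), 9-BBN (1.5 equiv), THF, 0 °C to rt, 3 h; then 12, Pd(OAc)2 (5 mol %), SPhos (10 mol %), K3PO4 (3 M aq, 5 equiv), THF, 60 °C; work-up at pH 5–6, no peroxide
Reagents that add atoms: 9-borabicyclo[3.3.1]nonane (9-BBN), B1C2CCCC1CCC2 (boron cage, held in 14 only; only its hydrogen stays in 15)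
Why: Anti-Markovnikov hydroboration of the terminal alkene (faster than B–H attack on the hindered tertiary OH) followed by B-alkyl Suzuki–Miyaura coupling, in which zerovalent palladium bearing a bulky biaryl phosphine inserts into the hindered C–I bond and the hydroxyborate of 14 transfers its primary alkyl group; aldehyde, phenoxides and tertiary alcohol are tolerated and no stereocentre forms.

**Compound list**
1 | 5-methoxyresorcinol | COc1cc(O)cc(O)c1 | starting material
2 | 1-methoxy-3,5-bis(methoxymethoxy)benzene | COCOc1cc(OC)cc(OCOC)c1 | intermediate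
3 | [4-methoxy-2,6-bis(methoxymethoxy)phenyl]lithium (not isolated) | [Li]c1c(OCOC)cc(OC)cc1OCOC | intermediate
4 | 4-methoxy-2,6-bis(methoxymethoxy)benzaldehyde | COCOc1cc(OC)cc(OCOC)c1C=O | intermediate
5 | 1-(4-hydroxy-2-methoxyphenyl)ethanone | CC(=O)c1ccc(O)cc1OC | starting material
6 | 1-[2-methoxy-4-(methoxymethoxy)phenyl]ethanone | CC(=O)c1ccc(OCOC)cc1OC | intermediate
7 | (E)-1-[2-methoxy-4-(methoxymethoxy)phenyl]-3-[4-methoxy-2,6-bis(methoxymethoxy)phenyl]prop-2-en-1-one | COCOc1ccc(C(=O)/C=C/c2c(OCOC)cc(OC)cc2OCOC)c(OC)c1 | intermediate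
8 | {3-methoxy-1-[2-methoxy-4-(methoxymethoxy)phenyl]-3-[4-methoxy-2,6-bis(methoxymethoxy)phenyl]-1-oxopropan-2-yl}(phenyl)iodonium tosylate, racemic, not isolated | COCOc1ccc(C(=O)C([I+]c2ccccc2)C(OC)c2c(OCOC)cc(OC)cc2OCOC)c(OC)c1.Cc1ccc(S(=O)(=O)[O-])cc1 | intermediate
9 | 3,3-dimethoxy-1-[2-methoxy-4-(methoxymethoxy)phenyl]-2-[4-methoxy-2,6-bis(methoxymethoxy)phenyl]propan-1-one, racemic, not isolated | COCOc1ccc(C(=O)C(C(OC)OC)c2c(OCOC)cc(OC)cc2OCOC)c(OC)c1 | intermediate
10 | (4-hydroxy-2,6-dimethoxy-2,3-dihydro-1-benzofuran-3-yl)(4-hydroxy-2-methoxyphenyl)methanone, racemic diastereomer mixture, not isolated | COC1Oc2cc(OC)cc(O)c2C1C(=O)c1ccc(O)cc1OC | intermediate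
11 | 4-hydroxy-2-(4-hydroxy-2-methoxyphenyl)-6-methoxy-1-benzofuran-3-carbaldehyde | COc1cc(O)ccc1-c1oc2cc(OC)cc(O)c2c1C=O | intermediate
12 | 4-hydroxy-2-(4-hydroxy-2-methoxyphenyl)-5-iodo-6-methoxy-1-benzofuran-3-carbaldehyde | COc1cc(O)ccc1-c1oc2cc(OC)c(I)c(O)c2c1C=O | intermediate
13 | 2-methylbut-3-en-2-ol | C=CC(C)(C)O | starting material
14 | 4-(9-borabicyclo[3.3.1]nonan-9-yl)-2-methylbutan-2-ol (not isolated) | CC(C)(O)CCB1C2CCCC1CCC2 | intermediate
15 | 4-hydroxy-5-(3-hydroxy-3-methylbutyl)-2-(4-hydroxy-2-methoxyphenyl)-6-methoxy-1-benzofuran-3-carbaldehyde (achiral) | COc1cc(O)ccc1-c1oc2cc(OC)c(CCC(C)(C)O)c(O)c2c1C=O | target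

**Total step count:** 7. **Longest linear sequence:** 6 (1 → 2 → 4 → 7 → 11 → 12 → 15).

**Three steps most likely to fail**

Step 5. The oxidant may attack ring A itself through aryliodonium formation or over-oxidation. The MOM groups may fall off while oxidant is still present. The last stage may also leak to the 3-aroyl isomer. The fallback uses an epoxide and an acyl shift in place of the iodane and the aryl shift. It sets out from 7, where H2O2 and NaOH in MeOH (Weitz–Scheffer epoxidation) give the racemic trans-epoxy ketone F1. BF3·OEt2 in CH2Cl2 at −20 °C opens the epoxide at the ring-A benzylic carbon. The aroyl group then migrates with its bonding pair, acting as a formal acyl anion that reaches a benzylic cation, and gives the 2-aryl-3-oxopropanal F2. TsOH·H2O in MeOH at 40 °C, then (CF3)2CHOH at rt, removes the MOM groups and closes the furan, so the path comes back at 11.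

Step 6. Iodine may go to C7 (para to the 4-OH), to ring B, or enter twice. The fallback delivers the chain by a regiospecific sigmatropic shift instead of SEAr and sets out from 11.
- PivCl (1.0 equiv) with Et3N in CH2Cl2 at 0 °C acylates only the acidic, non-chelated ring-B phenol and gives the ring-B pivalate F3.
- Pd(PPh3)4-catalysed O-alkylation with tert-butyl 2-methylbut-3-en-2-yl carbonate in THF gives the 4-O-(1,1-dimethylallyl) ether F4.
- Heating in toluene at 110 °C triggers an aromatic Claisen rearrangement that can only reach C5 and gives the 5-prenyl phenol F5.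
- Mukaiyama hydration (Co(acac)2, PhSiH3, O2, THF) gives the tertiary alcohol pivalate F6.
- K2CO3 in MeOH removes the pivalate, and the path comes back at 15, bypassing 12 and step 7.

Step 7. Oxidative addition into a di-ortho-substituted, phenoxide-rich iodide may be slow, which would lead to protodeiodination. The borane may also reduce the aldehyde. The fallback replaces the sp3 coupling with vinylation and alkene saturation and sets out from 12 and 13. A Heck reaction (Pd(OAc)2, n-Bu4NCl, NaHCO3, DMF, 70 °C) gives the (E)-5-(3-hydroxy-3-methylbut-1-enyl)benzofuran F7. Alkene-selective hydrogenation (H2 at 1 atm, RhCl(PPh3)3, benzene/EtOH, rt) leaves the aldehyde untouched, and the path comes back at 15.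

**Further compounds**
F1 | step 5 | racemic trans-[2-methoxy-4-(methoxymethoxy)phenyl]{3-[4-methoxy-2,6-bis(methoxymethoxy)phenyl]oxiran-2-yl}methanone (one enantiomer drawn) | COCOc1ccc(C(=O)[C@H]2O[C@@H]2c2c(OCOC)cc(OC)cc2OCOC)c(OC)c1
F2 | step 5 | 3-[2-methoxy-4-(methoxymethoxy)phenyl]-2-[4-methoxy-2,6-bis(methoxymethoxy)phenyl]-3-oxopropanal (racemic, enolisable) | COCOc1ccc(C(=O)C(C=O)c2c(OCOC)cc(OC)cc2OCOC)c(OC)c1
F3 | step 6 | 4-(3-formyl-4-hydroxy-6-methoxy-1-benzofuran-2-yl)-3-methoxyphenyl pivalate | COc1cc(OC(=O)C(C)(C)C)ccc1-c1oc2cc(OC)cc(O)c2c1C=O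
F4 | step 6 | 4-[3-formyl-6-methoxy-4-(2-methylbut-3-en-2-yloxy)-1-benzofuran-2-yl]-3-methoxyphenyl pivalate | COc1cc(OC(=O)C(C)(C)C)ccc1-c1oc2cc(OC)cc(OC(C)(C)C=C)c2c1C=O
F5 | step 6 | 4-[3-formyl-4-hydroxy-6-methoxy-5-(3-methylbut-2-enyl)-1-benzofuran-2-yl]-3-methoxyphenyl pivalate | COc1cc(OC(=O)C(C)(C)C)ccc1-c1oc2cc(OC)c(CC=C(C)C)c(O)c2c1C=O
F6 | step 6 | 4-[3-formyl-4-hydroxy-5-(3-hydroxy-3-methylbutyl)-6-methoxy-1-benzofuran-2-yl]-3-methoxyphenyl pivalate | COc1cc(OC(=O)C(C)(C)C)ccc1-c1oc2cc(OC)c(CCC(C)(C)O)c(O)c2c1C=O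
F7 | step 7 | 4-hydroxy-5-[(E)-3-hydroxy-3-methylbut-1-enyl]-2-(4-hydroxy-2-methoxyphenyl)-6-methoxy-1-benzofuran-3-carbaldehyde | COc1cc(O)ccc1-c1oc2cc(OC)c(/C=C/C(C)(C)O)c(O)c2c1C=O
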